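**Strategy.** Locants follow bicyclo[9.3.1]pentadecane numbering of the target (C1 and C11 bridgeheads; C15 the formyl-bearing quaternary bridge; C12 the spiro-epoxide carbon). The cyclohexane C1–C15–C11–C12–C13–C14, with its aldehyde on C15, is read as a Diels–Alder adduct of a C15=C11 (E)-enal and a C12=C13–C14=C1 (E,E)-diene; the (Z,Z)-chain C2–C10 that joins C1 to C11 is the tether. One catalytic enantioselective cycloaddition of an acyclic pentaenal therefore forms C11–C12 and C15–C1, closes the six- and the twelve-membered rings and sets C1, C11 and C15. A silyloxymethyl group on the diene terminus later delivers the epoxide by α-chlorination, reduction and displacement with inversion.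

Key step: step 14

Remark: the target is read as (1R,3Z,7Z,11R,12S,15S), with the ring carbons cis on both trisubstituted double bonds of the twelve-membered ring.

Step 1
Reactants: 1 neryl acetate
Product: 3 (2Z)-3-methyl-6-oxohex-2-en-1-yl acetate, via secondary ozonide 2 (not isolated)
Conditions: O3 (1 equiv), CH2Cl2, −78 °C; then Me2S, −78 °C → rt
Reagents that add atoms: ozone, [O-][O+]=O
Why: Ozonolysis with reductive work-up; ozone should attack the electron-rich terminal trisubstituted alkene in preference to the alkene deactivated by the allylic acetate, so the (Z)-alkene survives.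

Step 2
Reactants: 3 (2Z)-3-methyl-6-oxohex-2-en-1-yl acetate; 4 ethyl 2-[bis(2,2,2-trifluoroethoxy)phosphoryl]propanoate
Product: 5 ethyl (2Z,6Z)-8-acetoxy-2,6-dimethylocta-2,6-dienoate
Conditions: KN(SiMe3)2, 18-crown-6, THF, −78 °C
Reagents that add atoms: none
Why: Still–Gennari olefination; fast elimination from the kinetic adduct of the trifluoroethyl phosphonate should give the (Z)-trisubstituted enoate.

Step 3
Reactants: 5 acetoxy dienoate
Product: 6 ethyl (2Z,6Z)-8-hydroxy-2,6-dimethylocta-2,6-dienoate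
Conditions: K2CO3 (0.2 equiv), EtOH, 0 °C → rt
Reagents that add atoms: none
Why: Base-catalysed transesterification (ethanolysis); the primary acetate is cleaved much faster than the conjugated α-branched ethyl ester, which ethanol leaves unchanged in any case.

Step 4
Reactants: 6 hydroxy dienoate
Product: 7 ethyl (2Z,6Z)-8-bromo-2,6-dimethylocta-2,6-dienoate
Conditions: CBr4, PPh3, CH2Cl2, 0 °C
Reagents that add atoms: carbon tetrabromide, BrC(Br)(Br)Br
Why: Appel bromination; SN2 displacement of the alkoxyphosphonium group at the primary allylic carbon keeps the (Z)-geometry.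

Step 5
Reactants: 8 (E)-pent-2-en-4-yn-1-ol
Product: 9 (E)-triethyl(pent-2-en-4-yn-1-yloxy)silane
Conditions: Et3SiCl, imidazole, CH2Cl2, 0 °C
Reagents that add atoms: chlorotriethylsilane, CC[Si](Cl)(CC)CC
Why: Silylation of a primary alcohol; the triethylsilyl ether is chosen because it can later be oxidised directly to the aldehyde.

Step 6
Reactants: 9 silyl enyne; 7 bromo dienoate
Product: 11 ethyl (2Z,6Z,9E,11E)-2,6-dimethyl-13-[(triethylsilyl)oxy]trideca-2,6,9,11-tetraenoate, via dienylzirconocene chloride 10 (not isolated)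
Conditions: Cp2Zr(H)Cl, THF, rt; then 7, Pd(PPh3)4 (5 mol %), ZnCl2 (0.2 equiv), THF, 0 °C → rt
Reagents that add atoms: chlorobis(cyclopentadienyl)hydridozirconium, [H][Zr](Cl)(C1C=CC=C1)C1C=CC=C1 (atoms of 10 only)
Why: syn-Hydrozirconation of the terminal alkyne gives the (1E,3E)-dienylmetal, and palladium-catalysed allyl–alkenyl cross-coupling of the Negishi type joins it to the primary terminus of the allylic bromide with retention of both geometries.

Step 7
Reactants: 11 tetraenoate
Product: 12 (2Z,6Z,9E,11E)-2,6-dimethyl-13-[(triethylsilyl)oxy]trideca-2,6,9,11-tetraen-1-ol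
Conditions: iBu2AlH (2.2 equiv), CH2Cl2, −78 °C; aq. potassium sodium tartrate
Reagents that add atoms: none
Why: Aluminium hydride 1,2-reduction of the enoate to the allylic alcohol, which leaves the silyl ether and all alkenes untouched.

Step 8
Reactants: 12 tetraenol
Product: 14 triethyl{[(2E,4E,7Z,11Z)-13-bromo-8,12-dimethyltrideca-2,4,7,11-tetraen-1-yl]oxy}silane, via allylic mesylate 13 (not isolated)
Conditions: MeSO2Cl, Et3N, CH2Cl2, −40 °C; then LiBr, THF, 0 °C
Reagents that add atoms: methanesulfonyl chloride, CS(=O)(=O)Cl (atoms of 13 only); lithium bromide, [Li+].[Br-]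
Why: Mesylation followed by SN2 displacement with bromide under non-acidic conditions converts the allylic alcohol into the bromide without loss of the silyl ether or of the (Z)-geometry.

Step 9
Reactants: 14 tetraenyl bromide
Product: 15 (4Z,8Z,11E,13E)-4,8-dimethyl-15-[(triethylsilyl)oxy]pentadeca-4,8,11,13-tetraenenitrile
Conditions: CH3CN (3 equiv), LiN(iPr)2, THF, −78 °C; then 14, −78 → −20 °C
Reagents that add atoms: acetonitrile, CC#N
Why: SN2 alkylation of lithiated acetonitrile (in excess, to suppress dialkylation) at the primary allylic bromide adds the two carbons that become C10 and C11.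

Step 10
Reactants: 15 tetraenenitrile
Product: 17 (4Z,8Z,11E,13E)-4,8-dimethyl-15-[(triethylsilyl)oxy]pentadeca-4,8,11,13-tetraenal, via N-aluminoaldimine 16 (not isolated)
Conditions: iBu2AlH (1.2 equiv), toluene, −78 °C; then aq. potassium sodium tartrate, SiO2
Reagents that add atoms: diisobutylaluminium hydride, CC(C)C[AlH]CC(C)C (atoms of 16 only); water, O
Why: Partial reduction of the nitrile: one hydride transfer stops at the N-metallated imine, which hydrolyses to the aldehyde on mild aqueous work-up.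

Step 11
Reactants: 18 5-bromo-2-methylpent-2-ene
Product: 19 (4-methylpent-3-en-1-yl)triphenylphosphonium bromide
Conditions: PPh3, MeCN, reflux
Reagents that add atoms: triphenylphosphine, c1ccc(cc1)P(c1ccccc1)c1ccccc1
Why: SN2 quaternisation of triphenylphosphine by the primary bromide.

Step 12
Reactants: 19 phosphonium bromide
Product: 21 6-methyl-2-(triphenyl-λ5-phosphanylidene)hept-5-enal, via phosphonium ylide 20 (not isolated)
Conditions: NaN(SiMe3)2, THF, 0 °C; then HCO2Et, 0 °C → rt
Reagents that add atoms: ethyl formate, CCOC=O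
Why: C-Acylation of the non-stabilised ylide with ethyl formate, followed by loss of ethanol, gives the stabilised α-formyl ylide.

Step 13
Reactants: 17 tetraenal; 21 formyl ylide
Product: 22 (2E,6Z,10Z,13E,15E)-6,10-dimethyl-2-(4-methylpent-3-en-1-yl)-17-[(triethylsilyl)oxy]heptadeca-2,6,10,13,15-pentaenal
Conditions: toluene, 90 °C
Reagents that add atoms: none
Why: Wittig olefination with a stabilised ylide, which is expected to give the (E)-2-alkyl-2-enal (formyl group trans to the chain), the geometry the cycloaddition needs.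

Step 14
Reactants: 22 pentaenal
Product: 23 (1S,3Z,7Z,11S,12R,15S)-4,8-dimethyl-15-(4-methylpent-3-en-1-yl)-12-{[(triethylsilyl)oxy]methyl}bicyclo[9.3.1]pentadeca-3,7,13-triene-15-carbaldehyde
Conditions: (R)-3,3-diphenyl-1-(2-methylphenyl)tetrahydro-1H,3H-pyrrolo[1,2-c][1,3,2]oxazaborole (20 mol %), HN(SO2CF3)2 (17 mol %), CH2Cl2 (1 mM), −78 → −20 °C
Reagents that add atoms: none
Why: The protonated oxazaborolidine binds the formyl group of the s-trans (E)-enal, and the (E,E)-diene adds in a concerted, asynchronous [4+2] cycloaddition in which the bond from the enal β-carbon to the silyloxymethyl-bearing diene terminus (C11–C12) leads and C15–C1 follows. The closest known reactions are oxazaborolidinium-catalysed Diels–Alder additions to 2-substituted enals and the macrocycle-forming intramolecular Diels–Alder reactions of long-chain trienals. The cyclohexene closes through the two new σ-bonds, and the twelve-membered ring closes in the same event as the 1,3-bridging ring built from the C2–C10 tether, C1, C15 and C11. C15 and C11 are fixed relative to each other by the (E)-enal (pentenyl chain cis to C10), C1 and C12 by the (E,E)-diene (C2 and CH2OSiEt3 cis), the endo position of the bound formyl group puts it cis to C2 and trans to C10, and the (R)-catalyst, chosen by the accepted model in which an aryl group covers one face of the bound enal, should leave the Si face of the α-carbon open. The step needs cyclisation to beat bimolecular cycloaddition (1 mM), the bridged and not the fused orientation (the alkyl group on C1 stabilises the positive charge that builds up in the diene, the oxygen-bearing branch on C12 does not, so C12 is the nucleophilic terminus), endo selectivity (usual for Lewis-acid-bound enals with open-chain dienes) and inert trisubstituted alkenes (unactivated, and the catalyst carries no free acid).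

Step 15
Reactants: 23 bicyclic triene aldehyde
Product: 24 (1R,3Z,7Z,11S,12R,15S)-4,8-dimethyl-15-(4-methylpent-3-en-1-yl)-12-{[(triethylsilyl)oxy]methyl}bicyclo[9.3.1]pentadeca-3,7-diene-15-carbaldehyde
Conditions: H2 (1 atm), RhCl(PPh3)3 (10 mol %), benzene, rt
Reagents that add atoms: none
Why: Homogeneous hydrogenation with the rhodium phosphine complex is very sensitive to alkene substitution, so the cis-disubstituted ring alkene should be reduced while the three trisubstituted alkenes and the aldehyde remain.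

Step 16
Reactants: 24 silyl ether aldehyde
Product: 25 (1R,3Z,7Z,11S,12R,15S)-4,8-dimethyl-15-(4-methylpent-3-en-1-yl)bicyclo[9.3.1]pentadeca-3,7-diene-12,15-dicarbaldehyde
Conditions: (COCl)2, Me2SO, CH2Cl2, −78 → −30 °C; then Et3N, −78 °C → rt
Reagents that add atoms: none
Why: Swern oxidation applied directly to the primary triethylsilyl ether (cleavage by the chlorosulfonium salt, then ylide collapse) gives the aldehyde without passing through the free alcohol, which would form a lactol with the C15 formyl group.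

Step 17
Reactants: 25 dialdehyde
Product: 26 (1R,3Z,7Z,11R,12R,15S)-12-chloro-4,8-dimethyl-15-(4-methylpent-3-en-1-yl)bicyclo[9.3.1]pentadeca-3,7-diene-12,15-dicarbaldehyde
Conditions: N-chlorosuccinimide, pyrrolidine (20 mol %), CF3CO2H (20 mol %), CH2Cl2, 0 °C
Reagents that add atoms: N-chlorosuccinimide, O=C1CCC(=O)N1Cl
Why: Enamine-mediated α-chlorination; only the C12 aldehyde has an α-hydrogen, and chlorine should enter the exocyclic enamine anti to the C10 branch on the neighbouring C11, i.e. on the face of the C15 formyl group, which sets C12.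

Step 18
Reactants: 26 chloro dialdehyde
Product: 28 [(1R,3Z,7Z,11R,12S,15S)-4,8-dimethyl-15-(4-methylpent-3-en-1-yl)spiro[bicyclo[9.3.1]pentadeca-3,7-diene-12,2'-oxiran]-15-yl]methanol, via chlorohydrin diol 27 (not isolated)
Conditions: NaBH4, MeOH/THF, −20 → 0 °C; then K2CO3, MeOH, rt
Reagents that add atoms: none
Why: Borohydride reduction of both aldehydes, then Williamson-type oxirane closure: the primary alkoxide displaces the tertiary chloride with inversion at C12, so the oxygen ends on the face of the pentenyl chain and the CH2 on the face of the C15 carbinol carbon, as in the target.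

Step 19
Reactants: 28 epoxy alcohol
Product: 29 (1R,3Z,7Z,11R,12S,15S)-4,8-dimethyl-15-(4-methylpent-3-en-1-yl)spiro[bicyclo[9.3.1]pentadeca-3,7-diene-12,2'-oxirane]-15-carbaldehyde
Conditions: Dess–Martin periodinane, NaHCO3, CH2Cl2, 0 °C → rt
Reagents that add atoms: none
Why: Dess–Martin oxidation under bicarbonate buffer converts the neopentyl primary alcohol into the aldehyde without opening the spiro-epoxide.

**Compound list**

1 | neryl acetate, (2Z)-3,7-dimethylocta-2,6-dien-1-yl acetate | CC(C)=CCC/C(C)=C\COC(C)=O | starting material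
2 | (2Z)-5-(5,5-dimethyl-1,2,4-trioxolan-3-yl)-3-methylpent-2-en-1-yl acetate | CC(=O)OC/C=C(/C)CCC1OOC(C)(C)O1 | intermediate
3 | (2Z)-3-methyl-6-oxohex-2-en-1-yl acetate | CC(=O)OC/C=C(/C)CCC=O | intermediate
4 | ethyl 2-[bis(2,2,2-trifluoroethoxy)phosphoryl]propanoate | CCOC(=O)C(C)P(=O)(OCC(F)(F)F)OCC(F)(F)F | starting material
5 | ethyl (2Z,6Z)-8-acetoxy-2,6-dimethylocta-2,6-dienoate | CCOC(=O)/C(C)=C\CC/C(C)=C\COC(C)=O | intermediate
6 | ethyl (2Z,6Z)-8-hydroxy-2,6-dimethylocta-2,6-dienoate | CCOC(=O)/C(C)=C\CC/C(C)=C\CO | intermediate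
7 | ethyl (2Z,6Z)-8-bromo-2,6-dimethylocta-2,6-dienoate | CCOC(=O)/C(C)=C\CC/C(C)=C\CBr | intermediate
8 | (E)-pent-2-en-4-yn-1-ol | C#C/C=C/CO | starting material
9 | (E)-triethyl(pent-2-en-4-yn-1-yloxy)silane | C#C/C=C/CO[Si](CC)(CC)CC | intermediate
10 | chlorobis(cyclopentadienyl)[(1E,3E)-5-(triethylsilyloxy)penta-1,3-dien-1-yl]zirconium | CC[Si](CC)(CC)OC/C=C/C=C/[Zr](Cl)(C1C=CC=C1)C1C=CC=C1 | intermediate
11 | ethyl (2Z,6Z,9E,11E)-2,6-dimethyl-13-[(triethylsilyl)oxy]trideca-2,6,9,11-tetraenoate | CCOC(=O)/C(C)=C\CC/C(C)=C\C/C=C/C=C/CO[Si](CC)(CC)CC | intermediate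
12 | (2Z,6Z,9E,11E)-2,6-dimethyl-13-[(triethylsilyl)oxy]trideca-2,6,9,11-tetraen-1-ol | OC/C(C)=C\CC/C(C)=C\C/C=C/C=C/CO[Si](CC)(CC)CC | intermediate
13 | (2Z,6Z,9E,11E)-2,6-dimethyl-13-[(triethylsilyl)oxy]trideca-2,6,9,11-tetraen-1-yl methanesulfonate | CS(=O)(=O)OC/C(C)=C\CC/C(C)=C\C/C=C/C=C/CO[Si](CC)(CC)CC | intermediate
14 | triethyl{[(2E,4E,7Z,11Z)-13-bromo-8,12-dimethyltrideca-2,4,7,11-tetraen-1-yl]oxy}silane | BrC/C(C)=C\CC/C(C)=C\C/C=C/C=C/CO[Si](CC)(CC)CC | intermediate
15 | (4Z,8Z,11E,13E)-4,8-dimethyl-15-[(triethylsilyl)oxy]pentadeca-4,8,11,13-tetraenenitrile | N#CCC/C(C)=C\CC/C(C)=C\C/C=C/C=C/CO[Si](CC)(CC)CC | intermediate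
16 | N-(diisobutylalumanyl) imine of 17 | CC(C)C[Al](CC(C)C)N=CCC/C(C)=C\CC/C(C)=C\C/C=C/C=C/CO[Si](CC)(CC)CC | intermediate
17 | (4Z,8Z,11E,13E)-4,8-dimethyl-15-[(triethylsilyl)oxy]pentadeca-4,8,11,13-tetraenal | O=CCC/C(C)=C\CC/C(C)=C\C/C=C/C=C/CO[Si](CC)(CC)CC | intermediate
18 | 5-bromo-2-methylpent-2-ene | CC(C)=CCCBr | starting material
19 | (4-methylpent-3-en-1-yl)triphenylphosphonium bromide | CC(C)=CCC[P+](c1ccccc1)(c1ccccc1)c1ccccc1.[Br-] | intermediate
20 | (4-methylpent-3-en-1-ylidene)triphenyl-λ5-phosphane | CC(C)=CCC=P(c1ccccc1)(c1ccccc1)c1ccccc1 | intermediate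
21 | 6-methyl-2-(triphenyl-λ5-phosphanylidene)hept-5-enal | CC(C)=CCCC(C=O)=P(c1ccccc1)(c1ccccc1)c1ccccc1 | intermediate
22 | (2E,6Z,10Z,13E,15E)-6,10-dimethyl-2-(4-methylpent-3-en-1-yl)-17-[(triethylsilyl)oxy]heptadeca-2,6,10,13,15-pentaenal | O=C/C(CCC=C(C)C)=C/CC/C(C)=C\CC/C(C)=C\C/C=C/C=C/CO[Si](CC)(CC)CC | intermediate
23 | (1S,3Z,7Z,11S,12R,15S)-4,8-dimethyl-15-(4-methylpent-3-en-1-yl)-12-{[(triethylsilyl)oxy]methyl}bicyclo[9.3.1]pentadeca-3,7,13-triene-15-carbaldehyde | CC(C)=CCC[C@]1(C=O)[C@H]2C/C=C(/C)CC/C=C(/C)CC[C@H]1[C@@H](C=C2)CO[Si](CC)(CC)CC | intermediate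
24 | (1R,3Z,7Z,11S,12R,15S)-4,8-dimethyl-15-(4-methylpent-3-en-1-yl)-12-{[(triethylsilyl)oxy]methyl}bicyclo[9.3.1]pentadeca-3,7-diene-15-carbaldehyde | CC(C)=CCC[C@]1(C=O)[C@H]2C/C=C(/C)CC/C=C(/C)CC[C@H]1[C@@H](CC2)CO[Si](CC)(CC)CC | intermediate
25 | (1R,3Z,7Z,11S,12R,15S)-4,8-dimethyl-15-(4-methylpent-3-en-1-yl)bicyclo[9.3.1]pentadeca-3,7-diene-12,15-dicarbaldehyde | CC(C)=CCC[C@]1(C=O)[C@H]2C/C=C(/C)CC/C=C(/C)CC[C@H]1[C@@H](CC2)C=O | intermediate
26 | (1R,3Z,7Z,11R,12R,15S)-12-chloro-4,8-dimethyl-15-(4-methylpent-3-en-1-yl)bicyclo[9.3.1]pentadeca-3,7-diene-12,15-dicarbaldehyde | CC(C)=CCC[C@]1(C=O)[C@H]2C/C=C(/C)CC/C=C(/C)CC[C@H]1[C@](Cl)(CC2)C=O | intermediate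
27 | [(1R,3Z,7Z,11R,12R,15S)-12-chloro-4,8-dimethyl-15-(4-methylpent-3-en-1-yl)bicyclo[9.3.1]pentadeca-3,7-diene-12,15-diyl]dimethanol | CC(C)=CCC[C@]1(CO)[C@H]2C/C=C(/C)CC/C=C(/C)CC[C@H]1[C@](Cl)(CC2)CO | intermediate
28 | [(1R,3Z,7Z,11R,12S,15S)-4,8-dimethyl-15-(4-methylpent-3-en-1-yl)spiro[bicyclo[9.3.1]pentadeca-3,7-diene-12,2'-oxiran]-15-yl]methanol | CC(C)=CCC[C@]1(CO)[C@H]2C/C=C(/C)CC/C=C(/C)CC[C@H]1[C@@]1(CC2)CO1 | intermediate
29 | (1R,3Z,7Z,11R,12S,15S)-4,8-dimethyl-15-(4-methylpent-3-en-1-yl)spiro[bicyclo[9.3.1]pentadeca-3,7-diene-12,2'-oxirane]-15-carbaldehyde | CC(C)=CCC[C@]1(C=O)[C@H]2C/C=C(/C)CC/C=C(/C)CC[C@H]1[C@@]1(CC2)CO1 | target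

**Step count.** 19 steps in total; longest linear sequence 16 steps (steps 1–4, 6–10 and 13–19, from neryl acetate).

**Steps most likely to fail**

1. Step 14. The twelve-membered ring closure has a low effective molarity, so intermolecular cycloaddition and oligomerisation can outrun it. The fused orientation, the exo adduct, or cationic attack of a trisubstituted alkene on the activated enal can also divert material. Fallback (sets out from 14 and 21, returns at 25): the cycloaddition is run between two molecules and the large ring is closed afterwards.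
   - Bromide 14 and NaSO2Ph in DMF should give the allylic sulfone F1.
   - Ylide 21 and bromoacetaldehyde should give the bromo enal F2.
   - The same oxazaborolidinium catalyst should join F1 and F2 at normal concentration to the cyclohexene F3, with the same endo and facial control.
   - iBu2AlH at −78 °C should give the alcohol F4, and Et3SiCl with imidazole its silyl ether F5.
   - KN(SiMe3)2 in THF under high dilution should close the twelve-membered ring by alkylation of the allylic sulfone anion with the primary bromide, giving F6.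
   - Na(Hg) with Na2HPO4 in MeOH should remove the sulfonyl group to give F7.
   - Hydrogenation as in step 15 should give F8, and Swern oxidation of both triethylsilyl ethers should give 25.

2. Step 15. The hindered ring alkene may be hydrogenated slowly, with competing reduction or migration of a trisubstituted alkene and decarbonylation of the aldehyde. Fallback (sets out from 23, returns at 25): the order is changed so that no alkene has to be hydrogenated.
   - Swern oxidation of the silyl ether of 23, followed by DBU, should move the ring double bond into conjugation and give the enal F9.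
   - Its double bond is then the only one that can be activated as an iminium ion; transfer hydrogenation with diethyl 2,6-dimethyl-1,4-dihydropyridine-3,5-dicarboxylate and dibenzylammonium trifluoroacetate should give 25.

3. Step 17. Enamine formation at the congested α-carbon may be slow, or chlorine may enter on the face cis to the C10 branch, which after inversion would give the C12 epimer. Fallback (sets out from 25, returns at 28): if electrophiles prefer that face, the preference is used with an oxygen electrophile and retention instead of chlorine and inversion.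
   - NaN(SiMe3)2 followed by 2-(phenylsulfonyl)-3-phenyloxaziridine should give the α-hydroxy dialdehyde F10.
   - NaBH4 should give the triol F11.
   - PPh3 with diisopropyl azodicarboxylate (Mitsunobu cyclodehydration of the 1,2-diol, the tertiary oxygen being kept) should close the oxirane to 28.

**Further compounds**

F1 | step 14 | triethyl{[(2E,4E,7Z,11Z)-8,12-dimethyl-13-(phenylsulfonyl)trideca-2,4,7,11-tetraen-1-yl]oxy}silane | O=S(=O)(C/C(C)=C\CC/C(C)=C\C/C=C/C=C/CO[Si](CC)(CC)CC)c1ccccc1
F2 | step 14 | (2E)-4-bromo-2-(4-methylpent-3-en-1-yl)but-2-enal | O=C/C(CCC=C(C)C)=C/CBr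
F3 | step 14 | 6-(bromomethyl)-2-[(2Z,6Z)-3,7-dimethyl-8-(phenylsulfonyl)octa-2,6-dien-1-yl]-1-(4-methylpent-3-en-1-yl)-5-{[(triethylsilyl)oxy]methyl}cyclohex-3-ene-1-carbaldehyde, ring configuration as in 23 | CC(C)=CCC[C@]1(C=O)[C@@H](C/C=C(/C)CC/C=C(/C)CS(=O)(=O)c2ccccc2)C=C[C@@H](CO[Si](CC)(CC)CC)[C@@H]1CBr
F4 | step 14 | primary alcohol from reduction of the formyl group of F3 | CC(C)=CCC[C@]1(CO)[C@@H](C/C=C(/C)CC/C=C(/C)CS(=O)(=O)c2ccccc2)C=C[C@@H](CO[Si](CC)(CC)CC)[C@@H]1CBr
F5 | step 14 | triethylsilyl ether of F4 | CC(C)=CCC[C@]1(CO[Si](CC)(CC)CC)[C@@H](C/C=C(/C)CC/C=C(/C)CS(=O)(=O)c2ccccc2)C=C[C@@H](CO[Si](CC)(CC)CC)[C@@H]1CBr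
F6 | step 14 | 9-(phenylsulfonyl) derivative of F7, C9 unassigned | CC(C)=CCC[C@]1(CO[Si](CC)(CC)CC)[C@H]2C/C=C(/C)CC/C=C(/C)C(S(=O)(=O)c3ccccc3)C[C@H]1[C@@H](C=C2)CO[Si](CC)(CC)CC
F7 | step 14 | (3Z,7Z)-4,8-dimethyl-15-(4-methylpent-3-en-1-yl)-12,15-bis{[(triethylsilyl)oxy]methyl}bicyclo[9.3.1]pentadeca-3,7,13-triene, configuration as in 23 | CC(C)=CCC[C@]1(CO[Si](CC)(CC)CC)[C@H]2C/C=C(/C)CC/C=C(/C)CC[C@H]1[C@@H](C=C2)CO[Si](CC)(CC)CC
F8 | step 14 | 13,14-dihydro derivative of F7 | CC(C)=CCC[C@]1(CO[Si](CC)(CC)CC)[C@H]2C/C=C(/C)CC/C=C(/C)CC[C@H]1[C@@H](CC2)CO[Si](CC)(CC)CC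
F9 | step 15 | (3Z,7Z)-4,8-dimethyl-15-(4-methylpent-3-en-1-yl)bicyclo[9.3.1]pentadeca-3,7,12-triene-12,15-dicarbaldehyde, C1, C11 and C15 as in 23 | CC(C)=CCC[C@]1(C=O)[C@H]2C/C=C(/C)CC/C=C(/C)CC[C@H]1C(C=O)=CC2
F10 | step 17 | 12-hydroxy derivative of 25, hydroxyl trans to the C15 formyl group | CC(C)=CCC[C@]1(C=O)[C@H]2C/C=C(/C)CC/C=C(/C)CC[C@H]1[C@@](O)(CC2)C=O
F11 | step 17 | triol from reduction of both formyl groups of F10 | CC(C)=CCC[C@]1(CO)[C@H]2C/C=C(/C)CC/C=C(/C)CC[C@H]1[C@@](O)(CC2)CO
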